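The cis-decahydroquinoline is cut at the ring-fusion bond C4a–C8a, shared by the piperidine ring (N1, C2, C3, C4, C4a, C8a) and the cyclohexane ring (C4a, C5, C6, C7, C8, C8a), with N1 on C8a and the hydrogens at C8a, C4a and C5 all cis. Cutting C4a–C8a together with C5–C6 gives an intramolecular Diels–Alder reaction of an (E)-N-dienyl carbamate with a (Z)-alkene that already carries the side chain; one step closes both rings and sets C4a, C5 and C8a. The precursor is an acyclic triene on an oxazolidinone whose O–CH2 arm, the later C2 methyl group, steers the facial course.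

Key step: step 11

Remark: locants (C2 … C8a, C1′ … C8′) are those of the decahydroquinoline core and the C5 side chain of the target and are used for all intermediates; 8 is assumed to be purchased as its pentane solution.

Step 1
Reactants: 1 1-bromo-4-chlorobutane; 2 (R)-2-propyloxirane
Product: 4 (R)-9-chlorononan-4-ol, via 4-chlorobutylmagnesium bromide 3 (not isolated)
Conditions: Mg, THF, rt; then CuI (10 mol%), 2, THF, −30 → 0 °C; 1 M HCl
Reagents that add atoms: none
Why: Copper-catalysed Grignard opening of a terminal epoxide occurs by SN2 attack at the CH2 terminus, so the carbinol centre of 2 is untouched and becomes C5′ (R); Mg inserts into C–Br in preference to C–Cl.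

Step 2
Reactants: 4 (R)-9-chlorononan-4-ol
Product: 5 (R)-tert-butyl[(9-chlorononan-4-yl)oxy]dimethylsilane
Conditions: TBSCl, imidazole, DMF, rt
Reagents that add atoms: tert-butyldimethylsilyl chloride, CC(C)(C)[Si](C)(C)Cl
Why: Standard imidazole-promoted silylation of a secondary alcohol; the silyl ether is chosen to last until the final acid step.

Step 3
Reactants: 5 (R)-tert-butyl[(9-chlorononan-4-yl)oxy]dimethylsilane
Product: 6 [(6R)-6-(tert-butyldimethylsilyloxy)nonyl]triphenylphosphonium iodide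
Conditions: NaI, PPh3, MeCN, reflux
Reagents that add atoms: triphenylphosphine, c1ccc(cc1)P(c1ccccc1)c1ccccc1; sodium iodide, [Na+].[I-]
Why: Finkelstein exchange in the flask gives the primary iodide, which quaternises PPh3 by SN2 substitution.

Step 4
Reactants: 7 tert-butyl (4R)-4-formyl-2,2-dimethyl-1,3-oxazolidine-3-carboxylate; 8 (−)-B-allyldiisopinocampheylborane [(−)-Ipc2B(allyl), built from (−)-α-pinene]
Product: 9 tert-butyl (4R)-4-[(1R)-1-hydroxybut-3-en-1-yl]-2,2-dimethyl-1,3-oxazolidine-3-carboxylate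
Conditions: Et2O, −78 °C → rt; then 3 M NaOH, 30% H2O2
Reagents that add atoms: none
Why: Asymmetric allylboration through a chair Zimmerman–Traxler transition state; the isopinocampheyl groups (reagent control) should set C3 as R, syn to the nitrogen at C2, overriding the modest Felkin (anti) bias of 7.

Step 5
Reactants: 9 tert-butyl (4R)-4-[(1R)-1-hydroxybut-3-en-1-yl]-2,2-dimethyl-1,3-oxazolidine-3-carboxylate
Product: 10 tert-butyl (4R)-4-[(1R)-1-(benzyloxy)but-3-en-1-yl]-2,2-dimethyl-1,3-oxazolidine-3-carboxylate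
Conditions: NaH, BnBr, Bu4NI (cat.), THF/DMF, 0 °C → rt
Reagents that add atoms: benzyl bromide, BrCc1ccccc1
Why: Williamson etherification; iodide catalysis makes O-benzylation faster than attack of the alkoxide on the Boc group.

Step 6
Reactants: 10 tert-butyl (4R)-4-[(1R)-1-(benzyloxy)but-3-en-1-yl]-2,2-dimethyl-1,3-oxazolidine-3-carboxylate
Product: 11 tert-butyl N-[(2R,3R)-3-(benzyloxy)-1-hydroxyhex-5-en-2-yl]carbamate
Conditions: TsOH·H2O (cat.), MeOH, rt
Reagents that add atoms: none
Why: Acid-catalysed transacetalisation removes the N,O-acetonide while the Boc group and the benzyl ether stay.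

Step 7
Reactants: 11 tert-butyl N-[(2R,3R)-3-(benzyloxy)-1-hydroxyhex-5-en-2-yl]carbamate
Product: 12 (4R)-4-[(1R)-1-(benzyloxy)but-3-en-1-yl]-1,3-oxazolidin-2-one
Conditions: NaH, THF, 0 °C → rt; H2O
Reagents that add atoms: none
Why: Intramolecular acyl substitution: the primary alkoxide adds to the Boc carbonyl and expels tert-butoxide; only the primary hydroxyl is free, so a single cyclic carbamate (N1–CO–O–CH2–C2) can form.

Step 8
Reactants: 12 (4R)-4-[(1R)-1-(benzyloxy)but-3-en-1-yl]-1,3-oxazolidin-2-one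
Product: 13 (3R)-3-(benzyloxy)-3-[(4R)-2-oxo-1,3-oxazolidin-4-yl]propanal
Conditions: O3, CH2Cl2, −78 °C; then PPh3, −78 °C → rt
Reagents that add atoms: ozone, [O-][O+]=O
Why: Ozonolysis with reductive work-up cleaves the terminal alkene to the aldehyde (the later C4a) without touching the stereocentres.

Step 9
Reactants: 6 [(6R)-6-(tert-butyldimethylsilyloxy)nonyl]triphenylphosphonium iodide; 13 (3R)-3-(benzyloxy)-3-[(4R)-2-oxo-1,3-oxazolidin-4-yl]propanal
Product: 15 (4R)-4-[(1R,3Z,9R)-1-(benzyloxy)-9-(tert-butyldimethylsilyloxy)dodec-3-en-1-yl]-1,3-oxazolidin-2-one, via phosphorus ylide 14 (not isolated)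
Conditions: 6 (2.2 equiv), NaN(SiMe3)2 (2.1 equiv), THF, −78 °C; then 13, −78 °C → rt
Reagents that add atoms: none
Why: Wittig reaction of a non-stabilised ylide under lithium-free conditions passes through the kinetically favoured cis-oxaphosphetane and should give the (Z)-alkene C4a=C5; the excess ylide absorbs the carbamate N–H.

Step 10
Reactants: 15 (4R)-4-[(1R,3Z,9R)-1-(benzyloxy)-9-(tert-butyldimethylsilyloxy)dodec-3-en-1-yl]-1,3-oxazolidin-2-one; 16 (E)-but-2-enal
Product: 17 (4R)-4-[(1R,3Z,9R)-1-(benzyloxy)-9-(tert-butyldimethylsilyloxy)dodec-3-en-1-yl]-3-[(1E)-buta-1,3-dien-1-yl]-1,3-oxazolidin-2-one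
Conditions: 16 (5 equiv), PPTS (10 mol%), 4 Å MS, toluene, 110 °C
Reagents that add atoms: none
Why: Acid-catalysed condensation of a cyclic N–H carbamate with an enolisable enal (N-acyl hemiaminal, N-acyliminium ion, loss of the γ-proton), as used for N-butadienyl lactams; the conjugated (E)-dienyl carbamate is the thermodynamic product.

Step 11
Reactants: 17 (4R)-4-[(1R,3Z,9R)-1-(benzyloxy)-9-(tert-butyldimethylsilyloxy)dodec-3-en-1-yl]-3-[(1E)-buta-1,3-dien-1-yl]-1,3-oxazolidin-2-one
Product: 18 (2R,3R,4aS,5S,8aR)-3-(benzyloxy)-5-[(5R)-5-(tert-butyldimethylsilyloxy)octyl]-1,2,3,4,4a,5,6,8a-octahydroquinoline with N1 and the C2–CH2O arm tied as the cyclic carbamate (tricyclic oxazolidinone)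
Conditions: toluene (0.01 M), BHT (cat.), sealed tube, 200 °C
Reagents that add atoms: none
Why: Concerted suprafacial [4+2] cycloaddition between the (E)-N-dienyl carbamate (N1–C8a=C8–C7=C6) and the tethered (Z)-alkene C4a=C5, the closest known type being the intramolecular Diels–Alder reaction of dienamides with unactivated olefins. The cyclohexene ring (C4a, C5, C6, C7, C8, C8a) closes by the cycloaddition itself through the new bonds C4a–C8a and C5–C6, and the piperidine ring (N1, C2, C3, C4, C4a, C8a) closes at the same C4a–C8a bond as the six-membered annulation of the four-atom tether onto the diene terminus, fused to the existing oxazolidinone. C5 relative to C4a follows from the Z geometry of the dienophile (H4a and H5 cis), and C8a relative to C4a from the endo position of the tether (C4 under C8), which gives the cis ring fusion. This endo mode is the one reached from the preferred rotamer about N1–C8a, with C8 turned away from the carbamate carbonyl and towards C2 and the tether in a chair. The sense relative to C2 is fixed by the oxazolidinone: its O–CH2 arm lies in the carbamate plane, so C3 leaves that plane on one face only, the alkene is delivered to that face of the diene, and C8 ends up trans to the O–CH2 arm across N1 (an open carbamate with a C2 methyl group would be driven by allylic 1,3-strain to the other face). The step needs endo (cis-fused) over exo (trans-fused) selectivity, and the axial C3 benzyloxy group points away from the diene and should not interfere.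

Step 12
Reactants: 18 tricyclic oxazolidinone (C7=C8 alkene, C3 benzyl ether)
Product: 19 (2R,3R,4aS,5S,8aR)-5-[(5R)-5-(tert-butyldimethylsilyloxy)octyl]decahydroquinolin-3-ol with N1 and the C2–CH2O arm tied as the cyclic carbamate
Conditions: H2 (1 atm), Pd/C, EtOAc/EtOH, rt
Reagents that add atoms: none
Why: Heterogeneous hydrogenation saturates the C7=C8 bond and hydrogenolyses the benzyl ether; no stereocentre is formed and the silyl ether and the carbamate stay.

Step 13
Reactants: 19 tricyclic oxazolidinone alcohol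
Product: 21 tert-butyl (2R,3R,4aS,5S,8aR)-5-[(5R)-5-(tert-butyldimethylsilyloxy)octyl]-3-hydroxy-2-(hydroxymethyl)octahydroquinoline-1(2H)-carboxylate, via amino diol 20 (not isolated)
Conditions: KOH, EtOH/H2O (3:1), 90 °C; cool, pH 9–10, Boc2O, rt → 40 °C
Reagents that add atoms: di-tert-butyl dicarbonate, CC(C)(C)OC(=O)OC(=O)OC(C)(C)C
Why: Hydroxide hydrolysis of the cyclic carbamate frees the secondary amine and the primary alcohol with loss of carbonate, and Boc2O without an acylation catalyst should acylate the amine in preference to the two hydroxyl groups.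

Step 14
Reactants: 21 N-Boc amino diol
Product: 22 tert-butyl (2R,3R,4aS,5S,8aR)-5-[(5R)-5-(tert-butyldimethylsilyloxy)octyl]-3-hydroxy-2-methyloctahydroquinoline-1(2H)-carboxylate
Conditions: 2-nitrobenzenesulfonylhydrazide, PPh3, diethyl azodicarboxylate, THF, −30 °C → rt
Reagents that add atoms: none
Why: Reductive Mitsunobu deoxygenation: the primary alcohol is displaced by the sulfonylhydrazide, sulfinic acid is lost to give the monoalkyl diazene, and loss of N2 leaves the C2 methyl group; the hindered secondary C3–OH should not be activated at this temperature and C2 is not touched.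

Step 15
Reactants: 22 N-Boc 2-methyl-3-ol; 23 (E)-oct-2-enoic acid
Product: 24 tert-butyl (2R,3R,4aS,5S,8aR)-5-[(5R)-5-(tert-butyldimethylsilyloxy)octyl]-2-methyl-3-{[(2E)-oct-2-enoyl]oxy}octahydroquinoline-1(2H)-carboxylate
Conditions: EDC·HCl, DMAP, CH2Cl2, 0 °C → rt
Reagents that add atoms: none
Why: Steglich esterification of the only free hydroxyl (nitrogen and C5′–O are blocked); the mild carbodiimide conditions should keep the (E)-2-enoate conjugated.

Step 16
Reactants: 24 N-Boc, O-TBS protected ester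
Product: 25 (2R,3R,4aS,5S,8aR)-5-[(5R)-5-hydroxyoctyl]-2-methyldecahydroquinolin-3-yl (2E)-oct-2-enoate (target)
Conditions: TFA/CH2Cl2/H2O (10:10:1), 0 °C → rt; sat. aq. NaHCO3
Reagents that add atoms: none
Why: Acidolysis removes the Boc group (tert-butyl cation and CO2) and the secondary silyl ether in one operation, while the enoate ester is stable to acid; bicarbonate work-up gives the free base.

Compound list
1 | 1-bromo-4-chlorobutane | ClCCCCBr | starting material
2 | (R)-2-propyloxirane | CCC[C@@H]1CO1 | starting material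
3 | 4-chlorobutylmagnesium bromide | ClCCCC[Mg]Br | intermediate
4 | (R)-9-chlorononan-4-ol | CCC[C@@H](O)CCCCCCl | intermediate
5 | (R)-tert-butyl[(9-chlorononan-4-yl)oxy]dimethylsilane | CCC[C@@H](O[Si](C)(C)C(C)(C)C)CCCCCCl | intermediate
6 | [(6R)-6-(tert-butyldimethylsilyloxy)nonyl]triphenylphosphonium iodide | CCC[C@@H](O[Si](C)(C)C(C)(C)C)CCCCC[P+](c1ccccc1)(c1ccccc1)c1ccccc1.[I-] | intermediate
7 | tert-butyl (4R)-4-formyl-2,2-dimethyl-1,3-oxazolidine-3-carboxylate | O=C[C@H]1COC(C)(C)N1C(=O)OC(C)(C)C | starting material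
8 | (−)-B-allyldiisopinocampheylborane | C=CCB([C@H]1C[C@H]2C[C@@H]([C@@H]1C)C2(C)C)[C@H]1C[C@H]2C[C@@H]([C@@H]1C)C2(C)C | starting material
9 | tert-butyl (4R)-4-[(1R)-1-hydroxybut-3-en-1-yl]-2,2-dimethyl-1,3-oxazolidine-3-carboxylate | C=CC[C@@H](O)[C@H]1COC(C)(C)N1C(=O)OC(C)(C)C | intermediate
10 | tert-butyl (4R)-4-[(1R)-1-(benzyloxy)but-3-en-1-yl]-2,2-dimethyl-1,3-oxazolidine-3-carboxylate | C=CC[C@@H](OCc1ccccc1)[C@H]1COC(C)(C)N1C(=O)OC(C)(C)C | intermediate
11 | tert-butyl N-[(2R,3R)-3-(benzyloxy)-1-hydroxyhex-5-en-2-yl]carbamate | C=CC[C@@H](OCc1ccccc1)[C@@H](CO)NC(=O)OC(C)(C)C | intermediate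
12 | (4R)-4-[(1R)-1-(benzyloxy)but-3-en-1-yl]-1,3-oxazolidin-2-one | C=CC[C@@H](OCc1ccccc1)[C@H]1COC(=O)N1 | intermediate
13 | (3R)-3-(benzyloxy)-3-[(4R)-2-oxo-1,3-oxazolidin-4-yl]propanal | O=CC[C@@H](OCc1ccccc1)[C@H]1COC(=O)N1 | intermediate
14 | [(6R)-6-(tert-butyldimethylsilyloxy)nonylidene]triphenylphosphorane | CCC[C@@H](O[Si](C)(C)C(C)(C)C)CCCCC=P(c1ccccc1)(c1ccccc1)c1ccccc1 | intermediate
15 | (4R)-4-[(1R,3Z,9R)-1-(benzyloxy)-9-(tert-butyldimethylsilyloxy)dodec-3-en-1-yl]-1,3-oxazolidin-2-one | CCC[C@@H](O[Si](C)(C)C(C)(C)C)CCCC/C=C\C[C@@H](OCc1ccccc1)[C@H]1COC(=O)N1 | intermediate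
16 | (E)-but-2-enal | C/C=C/C=O | starting material
17 | (4R)-4-[(1R,3Z,9R)-1-(benzyloxy)-9-(tert-butyldimethylsilyloxy)dodec-3-en-1-yl]-3-[(1E)-buta-1,3-dien-1-yl]-1,3-oxazolidin-2-one | CCC[C@@H](O[Si](C)(C)C(C)(C)C)CCCC/C=C\C[C@@H](OCc1ccccc1)[C@H]1COC(=O)N1/C=C/C=C | intermediate
18 | (2R,3R,4aS,5S,8aR)-3-(benzyloxy)-5-[(5R)-5-(tert-butyldimethylsilyloxy)octyl]-1,2,3,4,4a,5,6,8a-octahydroquinoline N1,C2-(carbonyloxymethylene) cyclic carbamate | O=C1OC[C@@H]2[C@H](OCc3ccccc3)C[C@H]4[C@@H](CCCC[C@H](O[Si](C)(C)C(C)(C)C)CCC)CC=C[C@H]4N12 | intermediate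
19 | (2R,3R,4aS,5S,8aR)-5-[(5R)-5-(tert-butyldimethylsilyloxy)octyl]decahydroquinolin-3-ol N1,C2-(carbonyloxymethylene) cyclic carbamate | O=C1OC[C@@H]2[C@H](O)C[C@H]3[C@@H](CCCC[C@H](O[Si](C)(C)C(C)(C)C)CCC)CCC[C@H]3N12 | intermediate
20 | (2R,3R,4aS,5S,8aR)-5-[(5R)-5-(tert-butyldimethylsilyloxy)octyl]-2-(hydroxymethyl)decahydroquinolin-3-ol | O[C@@H]1C[C@H]2[C@@H](CCCC[C@H](O[Si](C)(C)C(C)(C)C)CCC)CCC[C@H]2N[C@@H]1CO | intermediate
21 | tert-butyl (2R,3R,4aS,5S,8aR)-5-[(5R)-5-(tert-butyldimethylsilyloxy)octyl]-3-hydroxy-2-(hydroxymethyl)octahydroquinoline-1(2H)-carboxylate | O[C@@H]1C[C@H]2[C@@H](CCCC[C@H](O[Si](C)(C)C(C)(C)C)CCC)CCC[C@H]2N(C(=O)OC(C)(C)C)[C@@H]1CO | intermediate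
22 | tert-butyl (2R,3R,4aS,5S,8aR)-5-[(5R)-5-(tert-butyldimethylsilyloxy)octyl]-3-hydroxy-2-methyloctahydroquinoline-1(2H)-carboxylate | O[C@@H]1C[C@H]2[C@@H](CCCC[C@H](O[Si](C)(C)C(C)(C)C)CCC)CCC[C@H]2N(C(=O)OC(C)(C)C)[C@@H]1C | intermediate
23 | (E)-oct-2-enoic acid | CCCCC/C=C/C(=O)O | starting material
24 | tert-butyl (2R,3R,4aS,5S,8aR)-5-[(5R)-5-(tert-butyldimethylsilyloxy)octyl]-2-methyl-3-{[(2E)-oct-2-enoyl]oxy}octahydroquinoline-1(2H)-carboxylate | CCCCC/C=C/C(=O)O[C@@H]1C[C@H]2[C@@H](CCCC[C@H](O[Si](C)(C)C(C)(C)C)CCC)CCC[C@H]2N(C(=O)OC(C)(C)C)[C@@H]1C | intermediate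
25 | (2R,3R,4aS,5S,8aR)-5-[(5R)-5-hydroxyoctyl]-2-methyldecahydroquinolin-3-yl (2E)-oct-2-enoate | CCCCC/C=C/C(=O)O[C@@H]1C[C@H]2[C@@H](CCCC[C@H](O)CCC)CCC[C@H]2N[C@@H]1C | target

Total step count: 16. Longest linear sequence: 13 steps (7 → 25, steps 4–16); the side-chain branch (steps 1–3) joins at step 9.

Steps most likely to fail

Step 11. The unactivated (Z)-alkene may cyclise too slowly at temperatures the dienyl carbamate tolerates, or exo closure to the trans-fused isomer may compete. The fallback activates the dienophile and builds the side chain afterwards; it sets out from 13 and returns at 19. Still–Gennari olefination of 13 (methyl bis(2,2,2-trifluoroethyl)phosphonoacetate, KN(SiMe3)2, 18-crown-6, THF, −78 °C) should give methyl (2Z,5R)-5-(benzyloxy)-5-[(4R)-2-oxo-1,3-oxazolidin-4-yl]pent-2-enoate F1, and condensation with 16 as in step 10 the N-dienyl (Z)-enoate F2. Its ester is expected to take the endo position together with the tether, so cyclisation at about 130 °C in toluene should give the cis-fused cycloadduct methyl ester F3 with the same relative configuration at C4a, C5 and C8a. Reduction with i-Bu2AlH at −78 °C gives the C5 aldehyde F4, and methylenation (Ph3PCH3Br, KOt-Bu, THF) the C5 vinyl compound F5. In parallel, 2 is opened with allylmagnesium bromide and CuI to (R)-oct-7-en-4-ol F6, which is silylated (TBSCl, imidazole) to the silyl ether F7. Cross-metathesis of F5 with F7 (second-generation Grubbs catalyst, CH2Cl2, 40 °C) gives the side-chain alkene F8, and hydrogenation (H2, Pd/C), which saturates both C=C bonds and cleaves the benzyl ether, returns to 19.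

Step 10. Condensation at the hindered carbamate nitrogen may be slow, and the acid and heat may erode the silyl ether or the enamide geometry. The fallback replaces the carbonyl condensation by a C–N cross-coupling; it sets out from 15 and returns at 17. Takai iodo-olefination of acrolein (CHI3, CrCl2, THF) gives (E)-1-iodobuta-1,3-diene F9, which is coupled with the N–H of 15 (CuI, N,N′-dimethylethylenediamine, Cs2CO3, toluene, 80 °C; Goldberg-type N-alkenylation with retention of the alkene geometry) to give 17.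

Step 14. The Boc carbonyl may attack the activated CH2–O carbon and rebuild a cyclic carbamate, or the Mitsunobu activation may stay incomplete. The fallback replaces the diazene fragmentation by a halide and a radical reduction; it sets out from 21 and returns at 22. Iodination at 0 °C (I2, PPh3, imidazole, CH2Cl2, primary hydroxyl only) gives the primary iodide F10 (CH2I in place of the CH2OH of 21), which is reduced at once with Bu3SnH and AIBN in toluene at 80 °C to 22.

Further compounds
F1 | step 11 | methyl (2Z,5R)-5-(benzyloxy)-5-[(4R)-2-oxo-1,3-oxazolidin-4-yl]pent-2-enoate | COC(=O)/C=C\C[C@@H](OCc1ccccc1)[C@H]1COC(=O)N1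
F2 | step 11 | methyl (2Z,5R)-5-(benzyloxy)-5-{(4R)-3-[(1E)-buta-1,3-dien-1-yl]-2-oxo-1,3-oxazolidin-4-yl}pent-2-enoate | COC(=O)/C=C\C[C@@H](OCc1ccccc1)[C@H]1COC(=O)N1/C=C/C=C
F3 | step 11 | methyl (2R,3R,4aS,5S,8aR)-3-(benzyloxy)-1,2,3,4,4a,5,6,8a-octahydroquinoline-5-carboxylate N1,C2-(carbonyloxymethylene) cyclic carbamate | O=C1OC[C@@H]2[C@H](OCc3ccccc3)C[C@H]4[C@@H](C(=O)OC)CC=C[C@H]4N12
F4 | step 11 | (2R,3R,4aS,5S,8aR)-3-(benzyloxy)-1,2,3,4,4a,5,6,8a-octahydroquinoline-5-carbaldehyde N1,C2-(carbonyloxymethylene) cyclic carbamate | O=C1OC[C@@H]2[C@H](OCc3ccccc3)C[C@H]4[C@@H](C=O)CC=C[C@H]4N12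
F5 | step 11 | (2R,3R,4aS,5R,8aR)-3-(benzyloxy)-5-ethenyl-1,2,3,4,4a,5,6,8a-octahydroquinoline N1,C2-(carbonyloxymethylene) cyclic carbamate | O=C1OC[C@@H]2[C@H](OCc3ccccc3)C[C@H]4[C@@H](C=C)CC=C[C@H]4N12
F6 | step 11 | (R)-oct-7-en-4-ol | CCC[C@@H](O)CCC=C
F7 | step 11 | (R)-tert-butyldimethyl(oct-7-en-4-yloxy)silane | CCC[C@@H](O[Si](C)(C)C(C)(C)C)CCC=C
F8 | step 11 | (2R,3R,4aS,5R,8aR)-3-(benzyloxy)-5-[(1E,5R)-5-(tert-butyldimethylsilyloxy)oct-1-en-1-yl]-1,2,3,4,4a,5,6,8a-octahydroquinoline N1,C2-(carbonyloxymethylene) cyclic carbamate | O=C1OC[C@@H]2[C@H](OCc3ccccc3)C[C@H]4[C@@H](/C=C/CC[C@H](O[Si](C)(C)C(C)(C)C)CCC)CC=C[C@H]4N12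
F9 | step 10 | (E)-1-iodobuta-1,3-diene | I/C=C/C=C
F10 | step 14 | tert-butyl 5-[(5R)-5-(tert-butyldimethylsilyloxy)octyl]-3-hydroxy-2-(iodomethyl)octahydroquinoline-1(2H)-carboxylate (configuration as in 21) | O[C@@H]1C[C@H]2[C@@H](CCCC[C@H](O[Si](C)(C)C(C)(C)C)CCC)CCC[C@H]2N(C(=O)OC(C)(C)C)[C@@H]1CI
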